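Ring A is read (eremophilane numbering) as a butan-2-one unit, C2–C3(=O)–C4 plus its methyl, laid across C1 and C5 of a finished ring B. Everything rests on cutting C1–C2 and C4–C5. The precursor is a ring-B allylic alcohol: C1–OH on a C10=C5 enone (C9=O), C8 masked as a ketal, C7 isopropenyl set by catalysis. O-Vinylation with 2-iodobut-2-ene makes a temporary C1–O–C3 link. Its Claisen shift forges C4–C5 and unveils a C1=C10–C9=O acceptor, which enolate carbon C2 closes. The step exploits the C3 oxygen between C2 and C4 and the epimerisable C4 and C10, which drain into the all-equatorial cis-decalin.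

Key step: step 6

Remark on the chemistry: ring A = C1–C5 and C10, ring B = C5–C10, C14 is the methyl on C5 and C15 the methyl on C4. It is assumed that (R)-BINAP gives the (5R)-adduct 3 in step 1, by analogy with 1,4-additions to cyclohex-2-enone. The antipodal ligand is taken if the sense proves opposite.

Step 1
Reactants: 1 4,4-dimethoxycyclohexa-2,5-dien-1-one; 2 potassium trifluoro(prop-1-en-2-yl)borate
Product: 3 (5R)-4,4-dimethoxy-5-(prop-1-en-2-yl)cyclohex-2-en-1-one
Conditions: [Rh(cod)2]BF4 (3 mol %), (R)-BINAP, Et3N, toluene/H2O, 23 °C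
Reagents that add atoms: potassium trifluoro(prop-1-en-2-yl)borate (2), [K+].C=C(C)[B-](F)(F)F
Why: Hayashi–Miyaura-type rhodium-catalysed 1,4-addition to one of the two homotopic enone halves of the prochiral dienone, in which the BINAP-bound alkenylrhodium selects the face and so sets C7, a reaction type known for this borate next to a quinone-ketal carbon.

Step 2
Reactants: 3 (5R)-4,4-dimethoxy-5-(prop-1-en-2-yl)cyclohex-2-en-1-one
Product: 4 (5R)-4,4-dimethoxy-1-methyl-5-(prop-1-en-2-yl)cyclohex-2-en-1-ol (both carbinol epimers)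
Conditions: MeLi, Et2O, −78 °C; then H2O
Reagents that add atoms: methyllithium, [Li]C
Why: Hard organolithium 1,2-addition to the enone carbonyl installs C14, and the new carbinol centre is irrelevant because step 3 erases it.

Step 3
Reactants: 4 (5R)-4,4-dimethoxy-1-methyl-5-(prop-1-en-2-yl)cyclohex-2-en-1-ol
Product: 5 (5R)-6,6-dimethoxy-3-methyl-5-(prop-1-en-2-yl)cyclohex-2-en-1-one
Conditions: [C5H5NH][CrO3Cl] (pyridinium chlorochromate), NaOAc, 4 Å MS, CH2Cl2, 23 °C
Reagents that add atoms: pyridinium chlorochromate, [O-][Cr](=O)(=O)Cl.c1cc[nH+]cc1 (delivers the C9 carbonyl oxygen)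
Why: Babler–Dauben oxidative 1,3-transposition, in which the chromate ester shifts to C9 and is oxidised there, moves the carbonyl next to the ketal carbon C8 and leaves the methyl on the enone β-carbon C5.

Step 4
Reactants: 5 (5R)-6,6-dimethoxy-3-methyl-5-(prop-1-en-2-yl)cyclohex-2-en-1-one
Product: 8 (5R)-2-(hydroxymethyl)-6,6-dimethoxy-3-methyl-5-(prop-1-en-2-yl)cyclohex-2-en-1-one, via lithium dienolate 6 (not isolated), via deconjugated aldol 7 (not isolated)
Conditions: LiN(iPr)2, THF, −78 °C; CH2O (gas); H2O; then DBU (cat.), CH2Cl2, 23 °C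
Reagents that add atoms: formaldehyde, C=O
Why: C8 bears no hydrogen, so the amide base can only form the extended dienolate, which undergoes aldol addition to formaldehyde at its α-carbon C10 (bringing in C1) before DBU returns the double bond into conjugation.

Step 5
Reactants: 9 but-2-yne
Product: 11 (E)-2-iodobut-2-ene, via alkenylzirconocene chloride 10 (not isolated)
Conditions: Cp2Zr(H)Cl, CH2Cl2, 23 °C; then I2, 0 °C
Reagents that add atoms: iodine, II
Why: syn-Hydrozirconation of the symmetrical alkyne followed by iodinolysis with retention should give a single vinyl iodide.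

Step 6
Reactants: 8 (5R)-2-(hydroxymethyl)-6,6-dimethoxy-3-methyl-5-(prop-1-en-2-yl)cyclohex-2-en-1-one; 11 (E)-2-iodobut-2-ene
Product: 14 (4R,5R,7R,10S)-8,8-dimethoxy-10βH-eremophil-11-ene-3,9-dione (cis-decalin; 4β-methyl; 5β-methyl; 7β-isopropenyl), via allyl vinyl ether 12 (not isolated), via Claisen ketone 13 (not isolated)
Conditions: CuI (10 mol %), 3,4,7,8-tetramethyl-1,10-phenanthroline (20 mol %), Cs2CO3, o-xylene, 120 °C
Reagents that add atoms: (E)-2-iodobut-2-ene (11), C/C=C(\C)I
Why: Copper-catalysed Ullmann-type O-vinylation of 8 gives allyl vinyl ether 12, whose [3,3] Claisen shift (accelerated by the acyl group on the central allyl carbon C10) makes C4–C5, breaks C1–O and gives α-methylene ketone 13, after which carbonate enolises the new methyl ketone at C2 and this carbon adds to C1 in an intramolecular Michael reaction that makes C1–C2. The closest known reaction type is the domino copper-catalysed C–O coupling/Claisen rearrangement of allylic alcohols with vinyl iodides, here extended by a Michael ring closure. Ring A closes in a 6-endo-trig mode (enolate C2 onto the exocyclic C1=C10 acceptor), whereas aldol attack of C2 on C9 would give a strained bicyclo[3.3.1]nonane and is reversible. C5 is controlled by the C7 isopropenyl group, because the new bond forms axially on the ring-B face anti to it, so that the C5 methyl ends cis to the isopropenyl. C4 (α to C3=O) and C10 (α to C9=O) remain epimerisable under carbonate and should drain to the equatorial 4-methyl and the cis ring fusion, since a trans fusion would force the C5 methyl and the C7 isopropenyl into a 1,3-diaxial pair, so every vinyl ether geometry and every chair or boat pathway converges on one diastereomer. The step needs C4 to bond to C5 and C2 to C1, which is secured by the defined vinyl iodide (oxygen on C3, methyl on C4) and by the fact that only C2 can reach C1 in a six-membered transition state.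

Step 7
Reactants: 14 (4R,5R,7R,10S)-8,8-dimethoxy-10βH-eremophil-11-ene-3,9-dione
Product: 15 (3R,4R,5R,7R,9R,10S)-8,8-dimethoxy-10βH-eremophil-11-ene-3α,9β-diol
Conditions: Al(OiPr)3 (30 mol %), iPrOH/toluene, reflux, trace of acetone kept in the flask
Reagents that add atoms: none
Why: Meerwein–Ponndorf–Verley reduction under reversible hydride transfer equilibrates both carbinols, and the equatorial 3α- and 9β-alcohols should prevail because their axial epimers suffer 1,3-diaxial contacts with the C5 methyl and with C4 respectively.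

Step 8
Reactants: 15 (3R,4R,5R,7R,9R,10S)-8,8-dimethoxy-10βH-eremophil-11-ene-3α,9β-diol; 16 angelic acid ((Z)-2-methylbut-2-enoic acid)
Product: 18 3α-angeloyloxy-8,8-dimethoxy-10βH-eremophil-11-en-9β-ol, via mixed anhydride 17 (not isolated)
Conditions: 2,4,6-trichlorobenzoyl chloride, Et3N, toluene, 23 °C; then 15, 80 °C
Reagents that add atoms: angelic acid (16), C/C=C(/C)C(=O)O
Why: Yamaguchi-type mixed-anhydride esterification without a nucleophilic catalyst keeps the Z geometry and should acylate only the C3 hydroxyl, because the C9 hydroxyl is flanked by the fully substituted ketal carbon C8 and the ring-fusion carbon C10.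

Step 9
Reactants: 18 3α-angeloyloxy-8,8-dimethoxy-10βH-eremophil-11-en-9β-ol
Product: 19 3α-angeloyloxy-9β-hydroxy-10βH-eremophil-11-en-8-one
Conditions: LiBF4, MeCN/H2O (50:1), 23 °C
Reagents that add atoms: water, O
Why: Mild Lewis-acid-assisted hydrolysis of the dimethyl ketal unmasks the C8 ketone under nearly neutral conditions that should neither epimerise C7 or C9 nor move the isopropenyl double bond into conjugation.

Step 10
Reactants: 19 3α-angeloyloxy-9β-hydroxy-10βH-eremophil-11-en-8-one; 20 3-methylbut-2-enoyl chloride (senecioyl chloride)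
Product: 21 (3R,4R,5R,7R,9R,10S)-3α-angeloyloxy-9β-senecioyloxy-10βH-eremophil-11-en-8-one (target)
Conditions: pyridine, CH2Cl2, 0 °C
Reagents that add atoms: 3-methylbut-2-enoyl chloride (20), CC(C)=CC(=O)Cl
Why: O-Acylation of the now less hindered α-ketol hydroxyl with the acid chloride and the weak base pyridine should give the senecioate without disturbing the base-sensitive β,γ-unsaturated ketone.

Compound list
1 | 4,4-dimethoxycyclohexa-2,5-dien-1-one | COC1(OC)C=CC(=O)C=C1 | starting material
2 | potassium trifluoro(prop-1-en-2-yl)borate | [K+].C=C(C)[B-](F)(F)F | starting material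
3 | (5R)-4,4-dimethoxy-5-(prop-1-en-2-yl)cyclohex-2-en-1-one | C=C(C)[C@H]1CC(=O)C=CC1(OC)OC | intermediate
4 | (5R)-4,4-dimethoxy-1-methyl-5-(prop-1-en-2-yl)cyclohex-2-en-1-ol, carbinol epimers | C=C(C)[C@H]1CC(C)(O)C=CC1(OC)OC | intermediate
5 | (5R)-6,6-dimethoxy-3-methyl-5-(prop-1-en-2-yl)cyclohex-2-en-1-one | C=C(C)[C@H]1CC(C)=CC(=O)C1(OC)OC | intermediate
6 | lithium dienolate of 5 (exocyclic C5=C14) | [Li+].C=C(C)[C@H]1CC(=C)C=C([O-])C1(OC)OC | intermediate
7 | (5R)-2-(hydroxymethyl)-6,6-dimethoxy-3-methylidene-5-(prop-1-en-2-yl)cyclohexan-1-one, C2 epimers | C=C(C)[C@H]1CC(=C)C(CO)C(=O)C1(OC)OC | intermediate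
8 | (5R)-2-(hydroxymethyl)-6,6-dimethoxy-3-methyl-5-(prop-1-en-2-yl)cyclohex-2-en-1-one | C=C(C)[C@H]1CC(C)=C(CO)C(=O)C1(OC)OC | intermediate
9 | but-2-yne | CC#CC | starting material
10 | (E)-but-2-en-2-ylzirconocene chloride | C/C=[C-]\C.[Cl-].[Zr+4].c1cc[cH-]c1.c1cc[cH-]c1 | intermediate
11 | (E)-2-iodobut-2-ene | C/C=C(\C)I | intermediate
12 | (5R)-2-{[(E)-but-2-en-2-yloxy]methyl}-6,6-dimethoxy-3-methyl-5-(prop-1-en-2-yl)cyclohex-2-en-1-one | C=C(C)[C@H]1CC(C)=C(CO/C(C)=C/C)C(=O)C1(OC)OC | intermediate
13 | (3R,5R)-6,6-dimethoxy-3-methyl-2-methylidene-3-(3-oxobutan-2-yl)-5-(prop-1-en-2-yl)cyclohexan-1-one, side-chain epimers | C=C(C)[C@H]1C[C@](C)(C(C)C(C)=O)C(=C)C(=O)C1(OC)OC | intermediate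
14 | (4R,5R,7R,10S)-8,8-dimethoxy-10βH-eremophil-11-ene-3,9-dione | C=C(C)[C@H]1C[C@@]2(C)[C@H](CCC(=O)[C@@H]2C)C(=O)C1(OC)OC | intermediate
15 | (3R,4R,5R,7R,9R,10S)-8,8-dimethoxy-10βH-eremophil-11-ene-3α,9β-diol | C=C(C)[C@H]1C[C@@]2(C)[C@H](CC[C@@H](O)[C@@H]2C)[C@@H](O)C1(OC)OC | intermediate
16 | angelic acid | C/C=C(/C)C(=O)O | starting material
17 | angelic 2,4,6-trichlorobenzoic anhydride | C/C=C(/C)C(=O)OC(=O)c1c(Cl)cc(Cl)cc1Cl | intermediate
18 | 3α-angeloyloxy-8,8-dimethoxy-10βH-eremophil-11-en-9β-ol | C=C(C)[C@H]1C[C@@]2(C)[C@H](CC[C@@H](OC(=O)/C(C)=C\C)[C@@H]2C)[C@@H](O)C1(OC)OC | intermediate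
19 | 3α-angeloyloxy-9β-hydroxy-10βH-eremophil-11-en-8-one | C=C(C)[C@H]1C[C@@]2(C)[C@H](CC[C@@H](OC(=O)/C(C)=C\C)[C@@H]2C)[C@@H](O)C1=O | intermediate
20 | 3-methylbut-2-enoyl chloride | CC(C)=CC(=O)Cl | starting material
21 | (3R,4R,5R,7R,9R,10S)-3α-angeloyloxy-9β-senecioyloxy-10βH-eremophil-11-en-8-one | C=C(C)[C@H]1C[C@@]2(C)[C@H](CC[C@@H](OC(=O)/C(C)=C\C)[C@@H]2C)[C@@H](OC(=O)C=C(C)C)C1=O | target

Total step count: 10. Longest linear sequence: 9 steps (steps 1–4 and 6–10; step 5 is a one-step side branch).

Steps most likely to fail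

Step 6. Under hot carbonate the hydroxymethyl enone may lose formaldehyde by deconjugation and retro-aldol cleavage, or lose water by vinylogous elimination, before the slow C–O coupling takes place. The fallback sets out from 8 and comes back at 14. Compound 8 is transesterified with ethyl 2-methyl-3-oxobutanoate (DMAP cat., toluene, reflux) to [(4R)-5,5-dimethoxy-2-methyl-6-oxo-4-(prop-1-en-2-yl)cyclohex-1-en-1-yl]methyl 2-methyl-3-oxobutanoate F1. Heating F1 in xylene without base triggers a Carroll rearrangement, in which the ester enol plays the part of the vinyl ether. Decarboxylation then gives 13, and a catalytic amount of DBU at 23 °C closes and equilibrates it to 14.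

Step 7. Hydride transfer to the hindered C9 carbonyl may be sluggish. Equilibration may also stay incomplete, leaving axial carbinols from kinetic delivery on the open faces.

Step 4. The aldol addition may revert, or the adduct may lose water to a cross-conjugated methylene ketone during reconjugation. The fallback sets out from 5 and comes back at 8. Dienolate 6 is quenched with I2 instead of formaldehyde, and the α-iodo ketone tautomerises to (5R)-2-iodo-6,6-dimethoxy-3-methyl-5-(prop-1-en-2-yl)cyclohex-2-en-1-one F2. Stille coupling of F2 with (tributylstannyl)methanol (Pd(PPh3)4, toluene, 80 °C) then delivers 8 without any reversible aldol step.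

Further compounds
F1 | step 6 | [(4R)-5,5-dimethoxy-2-methyl-6-oxo-4-(prop-1-en-2-yl)cyclohex-1-en-1-yl]methyl 2-methyl-3-oxobutanoate | C=C(C)[C@H]1CC(C)=C(COC(=O)C(C)C(C)=O)C(=O)C1(OC)OC
F2 | step 4 | (5R)-2-iodo-6,6-dimethoxy-3-methyl-5-(prop-1-en-2-yl)cyclohex-2-en-1-one | C=C(C)[C@H]1CC(C)=C(I)C(=O)C1(OC)OC
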